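The earlier runs and the new flask come from a simulation from invented constants; scatter was added.

I am asked for two orders and for the share of substrate that the larch flask has turned into target at 6.3 min.

the same everywhere: free catalyst 0.00240 M
- oak: substrate 0.0800 M; reagent 0.240 M
- ash: substrate 0.0800 M; reagent 0.120 M
- maple: substrate 0.120 M; reagent 0.240 M
- larch: substrate 0.0320 M; reagent 0.192 M; time 6.3 min

- oak run (time / min: [target] / M): 0.79: 0.0172; 1.6: 0.0278; 2.4: 0.0341; 3.1: 0.0377; 3.9: 0.0399; 4.7: 0.0413; 5.5: 0.0430; 6.3: 0.0427
- ash run (time / min: [target] / M): 0.79: 0.0099; 1.6: 0.0179; 2.4: 0.0235; 3.1: 0.0268; 3.9: 0.0296; 4.7: 0.0325; 5.5: 0.0337; 6.3: 0.0360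
- maple run (time / min: [target] / M): 0.79: 0.0216; 1.6: 0.0353; 2.4: 0.0446; 3.1: 0.0498; 3.9: 0.0559; 4.7: 0.0582; 5.5: 0.0613; 6.3: 0.0617

(readings scatter by 6 × 10⁻⁴ M)

- Overall: substrate + reagent -> target, with free catalyst as catalyst.
- Constant volume, constant temperature.
- Readings of a species count what is bound in complexes too.
- An order is taken over about fifteen percent of the charge, up and down.

- the exponent of [substrate] in the starting rate at the charge of the oak run (at the point where two percent of the substrate have become target) (one fixed amount of target, the same in the runs compared)
- the exponent of [reagent] in the starting rate at the charge of the oak run (at the point where two percent of the substrate have become target)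
- target in the larch run at 6.3 min, as a share of the substrate charged

1. The puzzle is in the oak run. Its readings flatten near 0.0427 M, yet by the overall equation 0.0373 M of substrate and 0.197 M of reagent are still in the oak flask at that point.

2. So I compare charges. The maple run has 1.50 times the substrate of the oak run, and its last reading is 1.44 times the oak one. The last two oak readings give 53.6%, which I call the end share: the fraction of the substrate charged that has become target once the curve is flat.

3. Next I compare reagent. The ash run, with half the reagent of the oak run, holds 0.0179 M at 1.6 min, while the oak run holds 0.0172 M at 0.79 min. At these two readings [reagent] × time is nearly the same and so is target, which puts my reagent order near 1.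

4. The larch run reaches 1.21 M min of [reagent] × time, and the oak run reaches that at 5.04 min, between its readings at 4.7 min and 5.5 min. I assume that the oak share at that point holds at the small larch charge, and so I commit to the mean of those two oak readings, 52.7% of the substrate charged, for the larch run, which is lower than the end share.

5. The forecast gives 0.6 for substrate, 0.87 for reagent and 57% for the larch run, on the ground that “the catalyst is most likely dying, and more slowly at low reagent”. Its reagent order is lower than mine and its share is higher than mine.

The flask gives 0.45 for substrate, 1.0 for reagent and 54.1% for the larch run.

    free catalyst + substrate ⇌ catalyst-substrate complex, settled at all times (18.40 M⁻¹)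
    catalyst-substrate complex + reagent → target + free catalyst + by-product (108.0 M⁻¹ min⁻¹)
    free catalyst + impurity → spent catalyst
    free catalyst + reagent → spent catalyst + reagent (4.698 M⁻¹ min⁻¹)

The target made in the ash run comes to half of the substrate charged at 9.26 min, against 3.99 min in the oak run. The larch share is 1.01 times the end share. On the ash charge the end share comes to 0.0428 M of target, more than the 0.0400 M that the ash run holds at 9.26 min.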